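**Your hunch.** You ask which flask ends with the longer chains, and your hunch is the longer run. I reckon by how much.

common to all: initiator 15 mM; impurity 12 mM

|  | free monomer | transfer agent | remark | time |
|---|---|---|---|---|
| teal | 0.75 M | 0.45 M | run made earlier |  |
| violet | 3 M | 0.45 M | run made earlier |  |
| Wednesday's | 1.5 M | 0.450 M |  | 4.0 h |
| Sunday's | 1.5 M | 0.450 M |  | 2.5 h |

- teal (time / h: monomer in chains / %): 0.200: 2.0; 0.667: 10.2; 1.00: 14.5; 2.00: 23.8; 2.50: 30.1; 3.00: 32.4
- violet (time / h: monomer in chains / %): 0.250: 7.8; 0.417: 15.9; 0.667: 25.6; 1.33: 44.2; 2.00: 52.8; 3.00: 67.7

(each reading ± 1 percentage point)

- the average divides the monomer in chains by the number of chains begun, living and dead together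
- the numbers in the tables scatter by 1 percentage point (one standard deviation)
- what may be going on: free monomer + initiator -> living end + monomer in chains; free monomer + living end -> monomer in chains + living end; living end + transfer agent -> dead chain; initiator + impurity -> spent initiator A; 2 initiator -> spent initiator B
- the earlier runs do not show the number of chains; that part of a forecast is a guess

- which of the two ends with the longer chains by the average number of monomer units in a chain (chains begun, living or dead) ("neither" if they lie within 10 %) (Wednesday's / Sunday's / neither)
- average number of monomer units in a chain (chains begun, living or dead) at the end, Wednesday's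
- average number of monomer units in a chain (chains begun, living or dead) at the end, Sunday's

**Same chains.** The two charges are identical, so I assume the same number of chains begins early in each, and the length ratio is then the conversion ratio. The earlier runs don't show that number, so I commit to no absolute length.

**Closed form.** Free monomer falls in proportion to c(free monomer)·c(living end). Transfer agent stands at 0.450 M against 15 mM of initiator, so c(transfer agent) stays near its charge and, if I treat the chains as begun at the start, c(living end) decays exponentially at a steady rate f. Integrating gives y = A(1 − exp(−f·t)), where y is ln of charged over present c(free monomer) and A is the ceiling.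

**Reading f.** Teal and violet share that transfer agent, and 1.5 M is their geometric middle, so I take the geometric mean of their y: 0.178 at 0.667 h and 0.452 at 2.00 h. Their ratio equals 1 + q + q·q, with q = exp(−f·0.667 h). That gives a reading of 0.270 h⁻¹, with the scatter of the runs in it, for my fade rate: the pseudo-first-order rate at which living ends die.

**My number.** The ceiling is 1.08, so conversion reaches 51.1 % in Wednesday's and 41.2 % in Sunday's. Wednesday's chains come out longer by a factor 1.24, which is beyond the margin.

**The result.** The forecast says Wednesday's, at 190 and 150, since “the longer run should have the longer average chains”. The flasks give Wednesday's, 336 against 268, a ratio of 1.25.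

    free monomer + initiator → living end + monomer in chains (k = 5.50 × 10⁻⁴ M⁻¹ s⁻¹)
    free monomer + living end → monomer in chains + living end, rate k2*[living end]*[free monomer] (k = 0.0360 M⁻¹ s⁻¹)
    living end + transfer agent → dead chain (kL = 1.50 × 10⁻⁴ M⁻¹ s⁻¹)
    initiator + impurity → spent initiator A (k = 0.490 M⁻¹ s⁻¹)
    2 initiator → spent initiator B (k = 0.0900 M⁻¹ s⁻¹)

In Wednesday's, initiator stands at 0 % by 2.00 h, with 2.50 mM of chains begun. Growth and transfer then run together, free monomer going from 60.9 % to 44.1 % while living end falls to 9.68 × 10⁻⁴ M. Sunday's ends with 2.50 mM of chains. My f puts the living share at 4.00 h at 34.0 %; Wednesday's holds 38.7 %.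

**More impurity.** The neighbour of Wednesday's charged with 0.030 M of impurity keeps the same transfer agent, so f again gives 34.0 % living. That neighbour holds 38.1 %, and its average is 428.

The runs come from a simulation on assumed constants, noise included.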